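**Abbreviations:** MOM = methoxymethyl; pin = pinacolato; (2R)-lavandulyl = (2R)-5-methyl-2-(prop-1-en-2-yl)hex-4-en-1-yl.

## Retrosynthetic overview

1. Target 28 comes from 26 by unmasking the 5-OMe and three MOM groups. Ring C is the only ring that is built. It is closed by a catalyst-controlled oxa-Michael addition of 2'-hydroxychalcone 25, which sets C2. The 6'-methyl ether forces closure through the oxygen next to the side chain, giving 8- and not 6-substitution.
2. Chalcone 24 comes from the aryllithium of lavandulyl arene 17 and cinnamoyl Weinreb amide 21, itself made by a Heck reaction of bromide 19 with 20.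
3. The lavandulyl chain of 17 is grown on ring A by three boron-to-carbon 1,2-shifts: an aryl shift onto ClCH2–B, a Pd-induced enantioselective benzyl shift onto a B-vinyl group with capture by isobutenyl bromide (sets C2''), and a stereoretentive Zweifel shift onto isopropenyl.
4. Rings A and B both come from resorcinol bis-MOM ether 2. Ring A needs meta C–H borylation, oxidation and methylation. Ring B needs dibromination and mono-methoxylation.

**Assumption:** the sense of induction of (Sp,Sp)-MandyPhos (step 5) is assigned by analogy; if it is opposite, the mirror-image ligand is used. The thiourea (step 12) is chosen to deliver (2S)-26.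

## Route

Step 1
Reactants: 1 resorcinol
Product: 2 1,3-bis(methoxymethoxy)benzene
Conditions: NaH (2.4 equiv), MOMCl (2.4 equiv), DMF, 0 °C → rt
Reagents that add atoms: chloromethyl methyl ether (MOMCl) COCCl
Why: Williamson-type O-alkylation gives the acetal ethers that later direct lithiation and serve both aromatic rings.

Step 2
Reactants: 2 1,3-bis(methoxymethoxy)benzene
Product: 4 3,5-bis(methoxymethoxy)phenol, via aryl pinacol boronate 3 (not isolated)
Conditions: [Ir(OMe)(cod)]2 (1 mol %), dtbpy (2 mol %), B2pin2 (0.55 equiv), THF, 80 °C; then 30 % H2O2, aq NaOH, 0 °C → rt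
Reagents that add atoms: bis(pinacolato)diboron CC1(C)OB(OC1(C)C)B1OC(C)(C)C(C)(C)O1 (boryl group of 3 only); hydrogen peroxide OO (phenol oxygen of 4)
Why: Sterically controlled Ir-catalysed C–H borylation reaches only the C–H meta to both ethers, and boronate oxidation in the same flask gives the 1,3,5-trioxygenated ring.

Step 3
Reactants: 4 3,5-bis(methoxymethoxy)phenol
Product: 5 1-methoxy-3,5-bis(methoxymethoxy)benzene
Conditions: MeI (1.5 equiv), K2CO3, acetone, reflux
Reagents that add atoms: iodomethane CI
Why: Williamson ether synthesis marks the future C5 oxygen with a group that survives organolithiums and acid and differs from the two MOM ethers.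

Step 4
Reactants: 5 1-methoxy-3,5-bis(methoxymethoxy)benzene
Product: 8 2-{[4-methoxy-2,6-bis(methoxymethoxy)phenyl]methyl}-4,4,5,5-tetramethyl-1,3,2-dioxaborolane, via aryllithium 6 (not isolated), via chloromethyl boronate complex 7 (not isolated)
Conditions: n-BuLi (1.05 equiv), THF, 0 °C, 1 h; ClCH2Bpin (1.1 equiv), −78 °C → rt, 12 h
Reagents that add atoms: 2-(chloromethyl)-4,4,5,5-tetramethyl-1,3,2-dioxaborolane ClCB1OC(C)(C)C(C)(C)O1; n-butyllithium [Li]CCCC (lithium of 6 and 7 only)
Why: Directed ortho-metalation occurs at the site chelated by both MOM groups, and the ate complex then undergoes a Matteson-type 1,2-shift of the electron-rich aryl group from boron to carbon with loss of chloride.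

Step 5
Reactants: 8 benzyl boronate; 9 vinylmagnesium bromide; 10 1-bromo-2-methylprop-1-ene
Product: 12 2-{(2R)-1-[4-methoxy-2,6-bis(methoxymethoxy)phenyl]-5-methylhex-4-en-2-yl}-4,4,5,5-tetramethyl-1,3,2-dioxaborolane, via vinyl boronate complex 11 (not isolated)
Conditions: 9 (1.05 equiv), NaOTf (3 equiv), THF, 0 °C → rt; then Pd(OAc)2 (2 mol %), (Sp,Sp)-MandyPhos (2.4 mol %), 10 (1.2 equiv), 60 °C, 16 h
Reagents that add atoms: none
Why: Proposed new method: an enantioselective Pd-induced 1,2-metallate shift in which a benzylic carbon flanked by two acetal ethers is the migrating group, which has not been shown; oxidative addition of 10 and bromide scavenging by NaOTf give a cationic isobutenyl-Pd(II) complex that binds one face of the vinyl group of four-coordinate boronate 11, the ArCH2–B bond anti to Pd shifts from boron to the adjacent carbon as Pd–C forms at the terminal carbon, and reductive elimination closes the prenyl C(sp3)–C(sp2) bond, so two C–C bonds and the (R) centre C2'' form at once under ligand control, provided the wide-bite-angle ligand favours the shift over direct benzyl or vinyl transmetalation; the closest known reaction type is the conjunctive cross-coupling of aryl-, alkyl- and alkenyl(vinyl)boronate complexes with C(sp2) triflates and halides.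

Step 6
Reactants: 12 (R)-secondary boronate; 13 2-bromopropene
Product: 17 5-methoxy-1,3-bis(methoxymethoxy)-2-[(2R)-lavandulyl]benzene, via isopropenyllithium 14 (not isolated), via isopropenyl boronate complex 15 (not isolated), via beta-iodo boronate 16 (not isolated)
Conditions: 13 (1.5 equiv), t-BuLi (3 equiv), Et2O, −78 °C; 12 in THF, −78 °C; I2, THF, −78 °C; NaOMe, MeOH, −78 °C → rt
Reagents that add atoms: tert-butyllithium [Li]C(C)(C)C (lithium of 14 and 15 only); iodine II (iodine of 16 only)
Why: In this Zweifel olefination, iodonium formation on the B-isopropenyl group triggers a 1,2-shift of the secondary carbon from boron to carbon with retention, and methoxide-induced anti elimination of B and I gives the isopropenyl group, so C2'' stays (R).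

Step 7
Reactants: 2 1,3-bis(methoxymethoxy)benzene
Product: 18 1,5-dibromo-2,4-bis(methoxymethoxy)benzene
Conditions: NBS (2.1 equiv), MeCN, 0 °C → rt
Reagents that add atoms: N-bromosuccinimide O=C1CCC(=O)N1Br
Why: Electrophilic aromatic bromination takes the two equivalent positions ortho/para to the ethers and leaves the hindered position between them untouched.

Step 8
Reactants: 18 1,5-dibromo-2,4-bis(methoxymethoxy)benzene
Product: 19 1-bromo-5-methoxy-2,4-bis(methoxymethoxy)benzene
Conditions: NaOMe (1.2 equiv), CuI (10 mol %), DMF/MeOH, 100 °C, stopped at about 80 % conversion, 18 recovered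
Reagents that add atoms: sodium methoxide [Na+].[O-]C
Why: In this Ullmann-type Cu-catalysed methoxylation, the dibromide reacts faster than the product because each bromine is activated by the other meta bromine and there are two equivalent sites.

Step 9
Reactants: 19 1-bromo-5-methoxy-2,4-bis(methoxymethoxy)benzene; 20 N-methoxy-N-methylacrylamide
Product: 21 (E)-N-methoxy-3-[5-methoxy-2,4-bis(methoxymethoxy)phenyl]-N-methylprop-2-enamide
Conditions: Pd(OAc)2 (3 mol %), P(o-tol)3 (9 mol %), NaOAc, DMF, 110 °C
Reagents that add atoms: none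
Why: The Mizoroki–Heck reaction with an acrylamide gives the E-cinnamoyl unit directly at the oxidation level needed for ketone synthesis.

Step 10
Reactants: 17 lavandulyl arene; 21 cinnamoyl Weinreb amide
Product: 24 (E)-1-{6-methoxy-2,4-bis(methoxymethoxy)-3-[(2R)-lavandulyl]phenyl}-3-[5-methoxy-2,4-bis(methoxymethoxy)phenyl]prop-2-en-1-one, via aryllithium 22 (not isolated), via tetrahedral lithium adduct 23 (not isolated)
Conditions: n-BuLi (1.05 equiv), THF, 0 °C, 1 h; 21, −78 → 0 °C; sat. aq NH4Cl
Reagents that add atoms: n-butyllithium [Li]CCCC (lithium of 22 and 23 only)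
Why: Directed ortho-metalation at one of the two equivalent C–H sites between OMOM and OMe is followed by a Weinreb ketone synthesis, in which the hard aryllithium adds 1,2 and the chelated adduct prevents over-addition.

Step 11
Reactants: 24 fully protected chalcone
Product: 25 (E)-1-{2-hydroxy-6-methoxy-4-(methoxymethoxy)-3-[(2R)-lavandulyl]phenyl}-3-[5-methoxy-2,4-bis(methoxymethoxy)phenyl]prop-2-en-1-one
Conditions: conc. HCl (0.2 equiv), MeOH/THF 1:1, 0 °C → rt, TLC control
Reagents that add atoms: none
Why: In this acid-catalysed acetal exchange, the only MOM group ortho to the ketone, squeezed between acyl and lavandulyl, leaves fastest because its phenol is the best leaving group and ends hydrogen-bonded to C=O.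

Step 12
Reactants: 25 2'-hydroxychalcone
Product: 26 (2S)-5-methoxy-7-(methoxymethoxy)-2-[5-methoxy-2,4-bis(methoxymethoxy)phenyl]-8-[(2R)-lavandulyl]-2,3-dihydro-4H-chromen-4-one
Conditions: quinine- or quinidine-derived 3,5-bis(trifluoromethyl)phenyl thiourea (20 mol %, whichever pseudoenantiomer delivers the 2S flavanone), toluene, 35 °C, 72 h; chromatography
Reagents that add atoms: none
Why: In this bifunctional cinchona-thiourea catalysed intramolecular oxa-Michael addition, the quinuclidine deprotonates the 2'-OH while the thiourea binds the carbonyl, which sets (2S) under catalyst control; the 6'-OMe makes closure exergonic, and the minor C2 epimer is a diastereomer that is removed by chromatography.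

Step 13
Reactants: 26 protected flavanone
Product: 28 (2S)-2-(2,4-dihydroxy-5-methoxyphenyl)-5,7-dihydroxy-8-[(2R)-lavandulyl]-2,3-dihydro-4H-chromen-4-one, via 5-hydroxy tris-MOM flavanone 27 (not isolated)
Conditions: MgI2·OEt2 (3 equiv), THF, 55 °C; dilute HCl wash, no purification; 1.25 M HCl in MeOH, 40 °C
Reagents that add atoms: none
Why: Chelation-controlled ether cleavage, proven on 5-methoxy-8-prenylflavanones, removes only the methyl group peri to C=O, and acetal methanolysis then removes the MOM groups; no base is present, so C2 is not opened, and the alkenes and the 5'-OMe survive.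

## Compound list

1 | resorcinol | Oc1cccc(O)c1 | starting material
2 | 1,3-bis(methoxymethoxy)benzene | COCOc1cccc(OCOC)c1 | intermediate
3 | 2-[3,5-bis(methoxymethoxy)phenyl]-4,4,5,5-tetramethyl-1,3,2-dioxaborolane | COCOc1cc(OCOC)cc(B2OC(C)(C)C(C)(C)O2)c1 | intermediate
4 | 3,5-bis(methoxymethoxy)phenol | COCOc1cc(O)cc(OCOC)c1 | intermediate
5 | 1-methoxy-3,5-bis(methoxymethoxy)benzene | COCOc1cc(OC)cc(OCOC)c1 | intermediate
6 | [4-methoxy-2,6-bis(methoxymethoxy)phenyl]lithium | [Li]c1c(OCOC)cc(OC)cc1OCOC | intermediate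
7 | lithium (chloromethyl)[4-methoxy-2,6-bis(methoxymethoxy)phenyl](pinacolato)borate | [Li+].ClC[B-]1(c2c(OCOC)cc(OC)cc2OCOC)OC(C)(C)C(C)(C)O1 | intermediate
8 | 2-{[4-methoxy-2,6-bis(methoxymethoxy)phenyl]methyl}-4,4,5,5-tetramethyl-1,3,2-dioxaborolane | COCOc1cc(OC)cc(OCOC)c1CB1OC(C)(C)C(C)(C)O1 | intermediate
9 | vinylmagnesium bromide | C=C[Mg]Br | starting material
10 | 1-bromo-2-methylprop-1-ene | CC(C)=CBr | starting material
11 | bromomagnesium {[4-methoxy-2,6-bis(methoxymethoxy)phenyl]methyl}(vinyl)(pinacolato)borate | Br[Mg+].C=C[B-]1(Cc2c(OCOC)cc(OC)cc2OCOC)OC(C)(C)C(C)(C)O1 | intermediate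
12 | 2-{(2R)-1-[4-methoxy-2,6-bis(methoxymethoxy)phenyl]-5-methylhex-4-en-2-yl}-4,4,5,5-tetramethyl-1,3,2-dioxaborolane | CC1(C)OB(OC1(C)C)[C@H](CC=C(C)C)Cc1c(OCOC)cc(OC)cc1OCOC | intermediate
13 | 2-bromopropene | C=C(C)Br | starting material
14 | isopropenyllithium | [Li]C(C)=C | intermediate
15 | lithium isopropenyl boronate complex of 12 | [Li+].C=C(C)[B-]1([C@H](CC=C(C)C)Cc2c(OCOC)cc(OC)cc2OCOC)OC(C)(C)C(C)(C)O1 | intermediate
16 | beta-iodo tertiary boronate (1-iodo-2-boryl-2-methyl unit on the (R) carbon, new centre undefined) | CC1(C)OB(OC1(C)C)C(C)(CI)[C@H](CC=C(C)C)Cc1c(OCOC)cc(OC)cc1OCOC | intermediate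
17 | 5-methoxy-1,3-bis(methoxymethoxy)-2-[(2R)-5-methyl-2-(prop-1-en-2-yl)hex-4-en-1-yl]benzene | C=C(C)[C@H](CC=C(C)C)Cc1c(OCOC)cc(OC)cc1OCOC | intermediate
18 | 1,5-dibromo-2,4-bis(methoxymethoxy)benzene | COCOc1cc(OCOC)c(Br)cc1Br | intermediate
19 | 1-bromo-5-methoxy-2,4-bis(methoxymethoxy)benzene | COCOc1cc(OCOC)c(OC)cc1Br | intermediate
20 | N-methoxy-N-methylacrylamide | C=CC(=O)N(C)OC | starting material
21 | (E)-N-methoxy-3-[5-methoxy-2,4-bis(methoxymethoxy)phenyl]-N-methylprop-2-enamide | CON(C)C(=O)/C=C/c1cc(OC)c(OCOC)cc1OCOC | intermediate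
22 | aryllithium of 17 (Li between OMe and OMOM) | C=C(C)[C@H](CC=C(C)C)Cc1c(OCOC)cc(OC)c([Li])c1OCOC | intermediate
23 | tetrahedral lithium adduct of 22 and 21 | [Li+].C=C(C)[C@H](CC=C(C)C)Cc1c(OCOC)cc(OC)c(C([O-])(N(C)OC)/C=C/c2cc(OC)c(OCOC)cc2OCOC)c1OCOC | intermediate
24 | fully protected (E)-chalcone | C=C(C)[C@H](CC=C(C)C)Cc1c(OCOC)cc(OC)c(C(=O)/C=C/c2cc(OC)c(OCOC)cc2OCOC)c1OCOC | intermediate
25 | (E)-2'-hydroxychalcone | C=C(C)[C@H](CC=C(C)C)Cc1c(OCOC)cc(OC)c(C(=O)/C=C/c2cc(OC)c(OCOC)cc2OCOC)c1O | intermediate
26 | (2S,2''R)-5-O-methyl tris-MOM flavanone | C=C(C)[C@H](CC=C(C)C)Cc1c(OCOC)cc(OC)c2c1O[C@H](c1cc(OC)c(OCOC)cc1OCOC)CC2=O | intermediate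
27 | (2S,2''R)-5-hydroxy tris-MOM flavanone | C=C(C)[C@H](CC=C(C)C)Cc1c(OCOC)cc(O)c2c1O[C@H](c1cc(OC)c(OCOC)cc1OCOC)CC2=O | intermediate
28 | (2S)-2-(2,4-dihydroxy-5-methoxyphenyl)-5,7-dihydroxy-8-[(2R)-5-methyl-2-(prop-1-en-2-yl)hex-4-en-1-yl]-2,3-dihydro-4H-chromen-4-one | C=C(C)[C@H](CC=C(C)C)Cc1c(O)cc(O)c2c1O[C@H](c1cc(OC)c(O)cc1O)CC2=O | target

## Step count

Total step count: 13.
Longest linear sequence: 10 (steps 1–6 and 10–13).

## Steps most likely to fail

**Step 5 (the new step).**
- Risks: direct benzyl or vinyl transmetalation (Suzuki products), beta-hydride elimination, or a low enantiomer ratio.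
- The fallback uses known chemistry, sets out from 5 and comes back at 12.
- Compound 5 is lithiated as in step 4 and quenched with allyl bromide to give 2-allyl-5-methoxy-1,3-bis(methoxymethoxy)benzene F1.
- Pt(dba)3 with a TADDOL-derived phosphonite and B2pin2 effects enantioselective alkene diboration to (2R)-3-[4-methoxy-2,6-bis(methoxymethoxy)phenyl]propane-1,2-diyl bis(pinacol boronate) F2.
- In the same flask Pd(OAc)2/RuPhos/KOH couples only the primary C–B bond with 10 to give 12.
- Step 6 then follows unchanged.

**Step 12.**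
- Risks: the electron-rich, ortho-substituted B ring lowers the electrophilicity of the enone, so conversion or the C2 ratio may be poor.
- The fallback sets out from 25 and comes back at 26.
- NaOAc in refluxing EtOH closes the ring without stereocontrol to give 26 together with the (2R,2''R)-5-O-methyl tris-MOM flavanone F3.
- A kinetic resolution by asymmetric transfer hydrogenation follows (Cp*RhCl[(R,R)-TsDPEN], HCO2H/Et3N, EtOAc). It reduces only the 2R epimer, giving the far more polar (2R,4R)-cis-flavan-4-ol F4.
- Compound 26 is left unchanged and is separated on silica.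

**Step 13.**
- Risks: warm MgI2 may open the C ring and erode C2, or acid may cyclise the isopropenyl group onto the 7-OH.
- The fallback moves the setting of C2 to after the demethylation. It sets out from 25 and comes back at 27.
- Compound 25 is cyclised with NaOAc in EtOH to 26 plus its 2R epimer F3.
- The mixture is demethylated with MgI2·OEt2 and isolated as 27 plus the (2R,2''R)-5-hydroxy tris-MOM flavanone F5.
- The same transfer-hydrogenation resolution then turns F5 into the (2R,4R)-5-hydroxy cis-flavan-4-ol F6 and leaves 27.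
- Compound 27 is finished by the short acid methanolysis that forms the second half of step 13.

## Further compounds

F1 | step 5 | 2-allyl-5-methoxy-1,3-bis(methoxymethoxy)benzene | C=CCc1c(OCOC)cc(OC)cc1OCOC
F2 | step 5 | (2R)-3-[4-methoxy-2,6-bis(methoxymethoxy)phenyl]propane-1,2-diyl bis(pinacol boronate) | CC1(C)OB(OC1(C)C)[C@H](CB1OC(C)(C)C(C)(C)O1)Cc1c(OCOC)cc(OC)cc1OCOC
F3 | step 12 | (2R,2''R)-5-O-methyl tris-MOM flavanone | C=C(C)[C@H](CC=C(C)C)Cc1c(OCOC)cc(OC)c2c1O[C@@H](c1cc(OC)c(OCOC)cc1OCOC)CC2=O
F4 | step 12 | (2R,4R)-cis-flavan-4-ol from F3 | C=C(C)[C@H](CC=C(C)C)Cc1c(OCOC)cc(OC)c2c1O[C@@H](c1cc(OC)c(OCOC)cc1OCOC)C[C@H]2O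
F5 | step 13 | (2R,2''R)-5-hydroxy tris-MOM flavanone | C=C(C)[C@H](CC=C(C)C)Cc1c(OCOC)cc(O)c2c1O[C@@H](c1cc(OC)c(OCOC)cc1OCOC)CC2=O
F6 | step 13 | (2R,4R)-5-hydroxy cis-flavan-4-ol from F5 | C=C(C)[C@H](CC=C(C)C)Cc1c(OCOC)cc(O)c2c1O[C@@H](c1cc(OC)c(OCOC)cc1OCOC)C[C@H]2O
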